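**Strategy.** The route rests on disconnecting ring A at C1–C10 (labdane numbering). A monocyclic ring B precursor carries an exocyclic C10=C20 methylene, an ester tether on C5 ending in a 2-sulfonylallyl acceptor, the C9 side arm and a silyl-masked C8 carbinol. Iron-hydride hydrogen-atom transfer turns the methylene into the C20 methyl and a tertiary C10 radical, which closes ring A (6-endo) on C1. The step exploits the quaternary ring-fusion carbon C10: its angular methyl is made in the same operation, and the axial C17 methyl on C8 steers bonding to the α face, giving the trans-fused decalin.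

Key step: step 6

Remark: labdane numbering is used for all intermediates (C1–C10 ring carbons, C11–C16 side chain, C17 on C8, C18 and C19 on C4, C20 on C10; α is the face of H5, β the face of C20); the target is (4S,5R,8R,9R,10S,13E).

Step 1
Reactants: 1 3-methylcyclohex-2-en-1-one; 2 dimethyl(phenyl)(4,4,5,5-tetramethyl-1,3,2-dioxaborolan-2-yl)silane
Product: 3 (R)-3-[dimethyl(phenyl)silyl]-3-methylcyclohexan-1-one
Conditions: CuCl (cat.), chiral imidazolinium carbene precursor (cat., antipode giving the R ketone), NaOt-Bu (cat.), THF, −78 °C; aq. work-up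
Reagents that add atoms: none
Why: Copper-catalysed enantioselective conjugate silyl transfer, in which the chiral carbene ligand selects the enone face and so fixes C8, with silicon standing in for the later 8α-hydroxyl and the ring methyl becoming C17.

Step 2
Reactants: 3 (R)-3-[dimethyl(phenyl)silyl]-3-methylcyclohexan-1-one; 4 methyl bromoacetate
Product: 5 methyl 2-[(4R)-4-[dimethyl(phenyl)silyl]-4-methyl-2-oxocyclohexyl]acetate (mixture at C5)
Conditions: LiN(i-Pr)2, THF, −78 °C; then 4, −78 to −20 °C
Reagents that add atoms: none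
Why: Kinetic enolate alkylation, in which deprotonation should occur at the unhindered C5 methylene remote from the quaternary C8, and the C5 configuration is left open because it is corrected in step 3.

Step 3
Reactants: 5 methyl 2-[(4R)-4-[dimethyl(phenyl)silyl]-4-methyl-2-oxocyclohexyl]acetate; 6 2-(2-bromoethyl)-2-methyl-1,3-dioxolane
Product: 8 methyl 2-[(1S,3R,4R)-4-[dimethyl(phenyl)silyl]-4-methyl-3-[2-(2-methyl-1,3-dioxolan-2-yl)ethyl]-2-oxocyclohexyl]acetate, via C5-epimeric alkylation product 7 (not isolated)
Conditions: LiN(i-Pr)2 (1.05 equiv), THF, −78 °C; 6, DMPU, Bu4NI (cat.), −78 to 0 °C; then K2CO3 (cat.), MeOH, rt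
Reagents that add atoms: none
Why: Alkylation of a β-silyl enolate, formed at the only remaining α-methylene (C9), should occur anti to silicon and set C9, after which base epimerisation of the more accessible C5 should give the all-equatorial 2,6-cis ketone under thermodynamic control anchored by the fixed C8.

Step 4
Reactants: 8 methyl 2-[(1S,3R,4R)-4-[dimethyl(phenyl)silyl]-4-methyl-3-[2-(2-methyl-1,3-dioxolan-2-yl)ethyl]-2-oxocyclohexyl]acetate
Product: 9 methyl 2-[(1S,3R,4R)-4-[dimethyl(phenyl)silyl]-4-methyl-3-[2-(2-methyl-1,3-dioxolan-2-yl)ethyl]-2-methylidenecyclohexyl]acetate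
Conditions: Zn, CH2Br2, TiCl4, THF/CH2Cl2, 0 °C to rt
Reagents that add atoms: dibromomethane BrCBr
Why: Takai–Lombardo methylenation, a non-basic titanium–zinc carbenoid olefination that should convert the hindered C10 ketone into the C10=C20 methylene without epimerising C5 or C9 and without touching the ester or ketal.

Step 5
Reactants: 9 methyl 2-[(1S,3R,4R)-4-[dimethyl(phenyl)silyl]-4-methyl-3-[2-(2-methyl-1,3-dioxolan-2-yl)ethyl]-2-methylidenecyclohexyl]acetate; 10 2,3-bis(phenylsulfonyl)prop-1-ene
Product: 11 methyl 2-[(1S,3R,4R)-4-[dimethyl(phenyl)silyl]-4-methyl-3-[2-(2-methyl-1,3-dioxolan-2-yl)ethyl]-2-methylidenecyclohexyl]-4-(phenylsulfonyl)pent-4-enoate (mixture at C4)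
Conditions: LiN(i-Pr)2, THF, −78 °C; inverse addition to 10, −78 to −20 °C
Reagents that add atoms: none
Why: Ester enolate allylation by conjugate addition–elimination on the bis-sulfone installs C3, C2 and C1 as a 2-sulfonylallyl radical acceptor, and the new C4 centre is formed as an inconsequential mixture that is reset in step 8.

Step 6
Reactants: 11 methyl 2-[(1S,3R,4R)-4-[dimethyl(phenyl)silyl]-4-methyl-3-[2-(2-methyl-1,3-dioxolan-2-yl)ethyl]-2-methylidenecyclohexyl]-4-(phenylsulfonyl)pent-4-enoate
Product: 12 methyl 8α-[dimethyl(phenyl)silyl]-13,13-(ethylenedioxy)-2-(phenylsulfonyl)-14,15,18-trinorlabdan-19-oate (mixture at C2 and C4)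
Conditions: Fe(acac)3 (0.5 equiv), PhSiH3 (2.5 equiv), EtOH/ethylene glycol, 60 °C, high dilution
Reagents that add atoms: none
Why: Hydrogen-atom transfer from the iron hydride (from Fe(acac)3 and PhSiH3) to C20 of the electron-rich 1,1-disubstituted alkene gives the tertiary C10 radical and, in the same event, the C20 methyl; this nucleophilic radical adds to the unsubstituted terminus C1 of the sulfonyl-activated alkene, and the resulting α-sulfonyl radical is reduced and protonated by ethanol. The closest known reaction type is the iron-mediated reductive olefin coupling (a hydrogen-atom-transfer-initiated Giese addition), used here intramolecularly. Ring A closes in the 6-endo-trig mode, because attack at the sulfonyl-bearing C2 (5-exo) is polarity-mismatched and would join two fully substituted carbons. The new stereocentre C10 is controlled by ring B, which should react as the chair with the C5 tether, the C9 arm and the silyl group equatorial: the axial C17 methyl on C8 is 1,3-syn to the β lobe of the C10 radical and blocks it, so C1 should bond on the α face (cis to H5) and C20 should become β-axial, which is the trans ring fusion; C2 and C4 arise as mixtures that do not matter (C2 loses its substituent in step 7, C4 is reset in step 8). The step needs hydrogen-atom delivery to the exocyclic alkene and not to the vinyl sulfone, which the electron-rich against electron-poor character of the two alkenes should secure, and ring closure must outrun a second hydrogen-atom transfer to C10, which the polarity-matched intramolecular addition and high dilution favour.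

Step 7
Reactants: 12 methyl 8α-[dimethyl(phenyl)silyl]-13,13-(ethylenedioxy)-2-(phenylsulfonyl)-14,15,18-trinorlabdan-19-oate
Product: 13 methyl 8α-[dimethyl(phenyl)silyl]-13,13-(ethylenedioxy)-14,15,18-trinorlabdan-19-oate (mixture at C4)
Conditions: Na(Hg), Na2HPO4, MeOH/THF, −20 °C to rt
Reagents that add atoms: none
Why: Reductive desulfonylation (single-electron cleavage of the C–S bond by sodium amalgam under buffered conditions) removes the activating sulfone so that C2 becomes a methylene and no stereocentre remains there.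

Step 8
Reactants: 13 methyl 8α-[dimethyl(phenyl)silyl]-13,13-(ethylenedioxy)-14,15,18-trinorlabdan-19-oate
Product: 14 methyl 8α-[dimethyl(phenyl)silyl]-13,13-(ethylenedioxy)-14,15-dinorlabdan-19-oate
Conditions: LiN(i-Pr)2, THF/DMPU, −78 to 0 °C; MeI
Reagents that add atoms: iodomethane CI
Why: Ester enolate C-methylation, in which the electrophile should enter from the α (equatorial) face away from the 1,3-diaxial C20 methyl, so that the new methyl becomes C18 (equatorial) and the ester becomes the axial C19 group.

Step 9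
Reactants: 14 methyl 8α-[dimethyl(phenyl)silyl]-13,13-(ethylenedioxy)-14,15-dinorlabdan-19-oate
Product: 16 methyl 8α-hydroxy-13-oxo-14,15-dinorlabdan-19-oate, via fluorosilane ketone 15 (not isolated)
Conditions: HBF4·OEt2, CH2Cl2, 0 °C to rt; aq. HCl work-up; then KF, KHCO3, 30% H2O2, THF/MeOH, 50 °C
Reagents that add atoms: tetrafluoroboric acid F[B-](F)(F)F.[H+] (fluorine of 15 only); hydrogen peroxide OO; water O
Why: Fleming–Tamao oxidation, in which acid removes the phenyl group from silicon (and unmasks the C13 ketone) and peroxide then induces 1,2-migration of C8 from silicon to oxygen with retention, which should give the 8α-hydroxyl with C17 β.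

Step 10
Reactants: 16 methyl 8α-hydroxy-13-oxo-14,15-dinorlabdan-19-oate; 17 triethyl phosphonoacetate
Product: 18 15-ethyl 19-methyl (13E)-8α-hydroxylabd-13-ene-15,19-dioate
Conditions: NaH, THF, then 17; 16, THF/toluene, reflux
Reagents that add atoms: none
Why: Horner–Wadsworth–Emmons olefination of the methyl ketone, in which the E-trisubstituted enoate is expected to predominate and any Z isomer is to be removed by chromatography.

Step 11
Reactants: 18 15-ethyl 19-methyl (13E)-8α-hydroxylabd-13-ene-15,19-dioate
Product: 19 (13E)-labd-13-ene-8α,15,19-triol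
Conditions: LiAlH4, THF, 0 °C to reflux
Reagents that add atoms: none
Why: Hydride reduction of both esters (1,2-reduction of the enoate and reduction of the hindered C19 ester) gives the two primary alcohols without creating a stereocentre.

Step 12
Reactants: 19 (13E)-labd-13-ene-8α,15,19-triol
Product: 21 (13E)-15-[(tert-butyldimethylsilyl)oxy]-8α-hydroxylabd-13-en-19-yl acetate, via 15-O-silyl diol 20 (not isolated)
Conditions: TBSCl (1.05 equiv), imidazole, CH2Cl2, −20 °C; then Ac2O, Et3N, DMAP (cat.), 0 °C to rt
Reagents that add atoms: tert-butyldimethylsilyl chloride CC(C)(C)[Si](C)(C)Cl; acetic anhydride CC(=O)OC(C)=O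
Why: Sterically controlled silylation followed by acylation in one pot, in which the unhindered allylic C15 hydroxyl should be silylated first, the neopentyl C19 hydroxyl is then acetylated and the tertiary C8 hydroxyl should not react.

Step 13
Reactants: 21 (13E)-15-[(tert-butyldimethylsilyl)oxy]-8α-hydroxylabd-13-en-19-yl acetate
Product: 22 (13E)-8α,15-dihydroxylabd-13-en-19-yl acetate (the target)
Conditions: Bu4NF, AcOH, THF, 0 °C to rt
Reagents that add atoms: none
Why: Fluoride-mediated desilylation, buffered with acetic acid so that the C19 acetate should neither migrate nor be cleaved.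

**Compound list**

1 | 3-methylcyclohex-2-en-1-one | CC1=CC(=O)CCC1 | starting material
2 | dimethyl(phenyl)(4,4,5,5-tetramethyl-1,3,2-dioxaborolan-2-yl)silane | C[Si](C)(c1ccccc1)B1OC(C)(C)C(C)(C)O1 | starting material
3 | (R)-3-[dimethyl(phenyl)silyl]-3-methylcyclohexan-1-one | O=C1C[C@](C)([Si](C)(C)c2ccccc2)CCC1 | intermediate
4 | methyl bromoacetate | COC(=O)CBr | starting material
5 | methyl 2-[(4R)-4-[dimethyl(phenyl)silyl]-4-methyl-2-oxocyclohexyl]acetate (mixture at C5) | O=C1C[C@](C)([Si](C)(C)c2ccccc2)CCC1CC(=O)OC | intermediate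
6 | 2-(2-bromoethyl)-2-methyl-1,3-dioxolane | CC1(CCBr)OCCO1 | starting material
7 | methyl 2-[(3R,4R)-4-[dimethyl(phenyl)silyl]-4-methyl-3-[2-(2-methyl-1,3-dioxolan-2-yl)ethyl]-2-oxocyclohexyl]acetate (C9 arm trans to silicon, mixture at C5) | O=C1[C@@H](CCC2(C)OCCO2)[C@](C)([Si](C)(C)c3ccccc3)CCC1CC(=O)OC | intermediate
8 | methyl 2-[(1S,3R,4R)-4-[dimethyl(phenyl)silyl]-4-methyl-3-[2-(2-methyl-1,3-dioxolan-2-yl)ethyl]-2-oxocyclohexyl]acetate (C5 and C9 arms cis and equatorial, silicon equatorial, C17 axial) | O=C1[C@@H](CCC2(C)OCCO2)[C@](C)([Si](C)(C)c3ccccc3)CC[C@H]1CC(=O)OC | intermediate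
9 | methyl 2-[(1S,3R,4R)-4-[dimethyl(phenyl)silyl]-4-methyl-3-[2-(2-methyl-1,3-dioxolan-2-yl)ethyl]-2-methylidenecyclohexyl]acetate | C=C1[C@@H](CCC2(C)OCCO2)[C@](C)([Si](C)(C)c3ccccc3)CC[C@H]1CC(=O)OC | intermediate
10 | 2,3-bis(phenylsulfonyl)prop-1-ene | C=C(CS(=O)(=O)c1ccccc1)S(=O)(=O)c1ccccc1 | starting material
11 | methyl 2-[(1S,3R,4R)-4-[dimethyl(phenyl)silyl]-4-methyl-3-[2-(2-methyl-1,3-dioxolan-2-yl)ethyl]-2-methylidenecyclohexyl]-4-(phenylsulfonyl)pent-4-enoate (mixture at C4) | C=C1[C@@H](CCC2(C)OCCO2)[C@](C)([Si](C)(C)c3ccccc3)CC[C@H]1C(CC(=C)S(=O)(=O)c1ccccc1)C(=O)OC | intermediate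
12 | methyl 8α-[dimethyl(phenyl)silyl]-13,13-(ethylenedioxy)-2-(phenylsulfonyl)-14,15,18-trinorlabdan-19-oate (trans-decalin: H5α, C20β, H9α, C17β; mixture at C2 and C4) | COC(=O)C1CC(S(=O)(=O)c3ccccc3)C[C@]2(C)[C@@H](CCC4(C)OCCO4)[C@](C)([Si](C)(C)c5ccccc5)CC[C@@H]12 | intermediate
13 | methyl 8α-[dimethyl(phenyl)silyl]-13,13-(ethylenedioxy)-14,15,18-trinorlabdan-19-oate (mixture at C4) | COC(=O)C1CCC[C@]2(C)[C@@H](CCC3(C)OCCO3)[C@](C)([Si](C)(C)c4ccccc4)CC[C@@H]12 | intermediate
14 | methyl 8α-[dimethyl(phenyl)silyl]-13,13-(ethylenedioxy)-14,15-dinorlabdan-19-oate (axial C19 ester, equatorial C18 methyl) | COC(=O)[C@@]1(C)CCC[C@]2(C)[C@@H](CCC3(C)OCCO3)[C@](C)([Si](C)(C)c4ccccc4)CC[C@@H]12 | intermediate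
15 | methyl 8α-[fluoro(dimethyl)silyl]-13-oxo-14,15-dinorlabdan-19-oate | COC(=O)[C@@]1(C)CCC[C@]2(C)[C@@H](CCC(C)=O)[C@](C)([Si](C)(C)F)CC[C@@H]12 | intermediate
16 | methyl 8α-hydroxy-13-oxo-14,15-dinorlabdan-19-oate | COC(=O)[C@@]1(C)CCC[C@]2(C)[C@@H](CCC(C)=O)[C@](C)(O)CC[C@@H]12 | intermediate
17 | triethyl phosphonoacetate | CCOC(=O)CP(=O)(OCC)OCC | starting material
18 | 15-ethyl 19-methyl (13E)-8α-hydroxylabd-13-ene-15,19-dioate | COC(=O)[C@@]1(C)CCC[C@]2(C)[C@@H](CC/C(C)=C/C(=O)OCC)[C@](C)(O)CC[C@@H]12 | intermediate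
19 | (13E)-labd-13-ene-8α,15,19-triol | OC[C@@]1(C)CCC[C@]2(C)[C@@H](CC/C(C)=C/CO)[C@](C)(O)CC[C@@H]12 | intermediate
20 | (13E)-15-[(tert-butyldimethylsilyl)oxy]labd-13-ene-8α,19-diol | OC[C@@]1(C)CCC[C@]2(C)[C@@H](CC/C(C)=C/CO[Si](C)(C)C(C)(C)C)[C@](C)(O)CC[C@@H]12 | intermediate
21 | (13E)-15-[(tert-butyldimethylsilyl)oxy]-8α-hydroxylabd-13-en-19-yl acetate | CC(=O)OC[C@@]1(C)CCC[C@]2(C)[C@@H](CC/C(C)=C/CO[Si](C)(C)C(C)(C)C)[C@](C)(O)CC[C@@H]12 | intermediate
22 | (13E)-8α,15-dihydroxylabd-13-en-19-yl acetate, (4S,5R,8R,9R,10S) | CC(=O)OC[C@@]1(C)CCC[C@]2(C)[C@@H](CC/C(C)=C/CO)[C@](C)(O)CC[C@@H]12 | target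

Total steps: 13. Longest linear sequence: 13 steps (1 to 22).

**Steps most likely to fail**

Step 6: the tertiary C10 radical may be quenched by a second hydrogen-atom transfer before it closes (net hydrogenation of the methylene), hydride may be delivered to the vinyl sulfone, or facial control may erode if ring B does not react through the all-equatorial chair. The fallback changes the bond-forming manifold and sets out from 9. The ester enolate of 9 (LiN(i-Pr)2) is alkylated with 1,3-diiodopropane to give methyl 2-[(1S,3R,4R)-4-[dimethyl(phenyl)silyl]-4-methyl-3-[2-(2-methyl-1,3-dioxolan-2-yl)ethyl]-2-methylidenecyclohexyl]-5-iodopentanoate F1. Hydrogen-atom transfer in the presence of a nickel co-catalyst (Mn(dpm)3, Ni(acac)2, PhSiH3, K2CO3) would then join C10 to C1 by nickel-mediated alkyl–alkyl coupling in place of conjugate addition. This comes back to the route at 13, so that step 7 is not needed.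

Step 3: enolisation may take place at the C5 methine or at the ester instead of C9, and substitution at the neopentyl-like C9 enolate may be slow enough for proton exchange to scramble the enolate. The fallback replaces the substitution by a Lewis-acid conjugate addition and sets out from 5. LiN(i-Pr)2 and Me3SiCl give methyl 2-[(4R)-4-[dimethyl(phenyl)silyl]-4-methyl-2-[(trimethylsilyl)oxy]cyclohex-2-en-1-yl]acetate F2, whose regioisomers can be separated before the carbon–carbon bond is made. Mukaiyama–Michael addition to but-3-en-2-one (TiCl4, CH2Cl2, −78 °C) gives methyl 2-[(3R,4R)-4-[dimethyl(phenyl)silyl]-4-methyl-2-oxo-3-(3-oxobutyl)cyclohexyl]acetate F3. Selective ketalisation of the unhindered methyl ketone (1,2-bis(trimethylsilyloxy)ethane, Me3SiOTf, −78 °C) comes back to the route at 7, which is equilibrated to 8 as in step 3.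

Step 1: the β-methyl group may slow the silyl transfer and lower the enantioselectivity at the quaternary centre. The fallback replaces catalysis by resolution and sets out from 1. Stoichiometric conjugate addition of (PhMe2Si)2CuLi gives racemic 3-[dimethyl(phenyl)silyl]-3-methylcyclohexan-1-one F4. Condensation with SAMP gives diastereomeric hydrazones, from which (S)-2-(methoxymethyl)-N-[(3R)-3-[dimethyl(phenyl)silyl]-3-methylcyclohexylidene]pyrrolidin-1-amine F5 is separated. Cleavage with aqueous oxalic acid comes back to the route at 3.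

Further compounds
F1 | step 6 | methyl 2-[(1S,3R,4R)-4-[dimethyl(phenyl)silyl]-4-methyl-3-[2-(2-methyl-1,3-dioxolan-2-yl)ethyl]-2-methylidenecyclohexyl]-5-iodopentanoate | C=C1[C@@H](CCC2(C)OCCO2)[C@](C)([Si](C)(C)c3ccccc3)CC[C@H]1C(CCCI)C(=O)OC
F2 | step 3 | methyl 2-[(4R)-4-[dimethyl(phenyl)silyl]-4-methyl-2-[(trimethylsilyl)oxy]cyclohex-2-en-1-yl]acetate | C[Si](C)(C)OC1=C[C@](C)([Si](C)(C)c2ccccc2)CCC1CC(=O)OC
F3 | step 3 | methyl 2-[(3R,4R)-4-[dimethyl(phenyl)silyl]-4-methyl-2-oxo-3-(3-oxobutyl)cyclohexyl]acetate | O=C1[C@@H](CCC(C)=O)[C@](C)([Si](C)(C)c2ccccc2)CCC1CC(=O)OC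
F4 | step 1 | racemic 3-[dimethyl(phenyl)silyl]-3-methylcyclohexan-1-one | CC1([Si](C)(C)c2ccccc2)CCCC(=O)C1
F5 | step 1 | (S)-2-(methoxymethyl)-N-[(3R)-3-[dimethyl(phenyl)silyl]-3-methylcyclohexylidene]pyrrolidin-1-amine | COC[C@@H]1CCCN1N=C1C[C@](C)([Si](C)(C)c2ccccc2)CCC1
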